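In a one-step world there is one clock and a yield that does not fall. These flasks have several clocks, so I laid them out as a ladder, fastest first.

| setting | alpha | eta | beta |
|---|---|---|---|
| electrophile | 0.16 M (fed, over 6.0 h) | 0.16 M | 0.16 M |
| nucleophile | 0.192 M | 0.192 M (fed, over 6.0 h) | 0.192 M |
| free base | 0.128 M | 0.128 M | 0.128 M |
| protic impurity | 0.0160 M | 0.0160 M | 0.0160 M |
| time | 8.0 h | 8.0 h | 8.0 h |
| remark | all else is in the flask from the start; the feed brings no volume worth counting | all else is in the flask from the start; the feed brings no volume worth counting | everything together at the start |
    electrophile + nucleophile ⇌ acid set free + target (K1 = 0.43, k1 = 4.64 × 10⁻⁴ M⁻¹ s⁻¹)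
    nucleophile + acid set free ⇌ protonated nucleophile, settled at all times (K2 = 150 M⁻¹)
    acid set free + free base ⇌ salt of the base, settled at all times (K3 = 2.9 × 10⁵ M⁻¹)
    nucleophile + target → over-reaction product (k4 = 2.32 × 10⁻⁴ M⁻¹ s⁻¹)
    nucleophile + protic impurity → quenched reagent (k5 = 0.00359 M⁻¹ s⁻¹)
- the flask that comes out highest in amount of target, in percent of the electrophile charged, or "all alike" when all lie within 1.5 percentage points (alpha / eta / beta / all alike)
- target at the end, in percent of the electrophile charged, alpha
- target at the end, in percent of the electrophile charged, eta
- target at the end, in percent of the electrophile charged, beta

The first rung is the acid. In beta at the start, the equilibrium constant times concentration is 37000 for the free base against 29 for the nucleophile, so I took the acid as held by the free base and treated the way back of formation as shut while free base stands. Next comes the impurity: its half-life at the charged nucleophile, 0.279 h, is shorter than the electrophile's 2.2 h, and the target's 4.3 h is longer still. So I let beta begin with 0.176 M of working nucleophile.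

On the third rung, formation and over-reaction both run on the same nucleophile, and dividing one rate by the other removes it, and time with it. Let a be the electrophile left and y the target, both as fractions of the electrophile charged, and let s be the selectivity factor, over-reaction's rate constant over formation's, 0.500. Then y = (a^s − a)/(1 − s). This curve tops at a = 25.0% with y = 50.0%, and the base charge covers more conversion than that peak needs.

The last rung is the clock. For the peak I reckoned beta's nucleophile at 0.0160 M, and the logarithmic mean of that and the start is 0.0667 M. Over 8.0 h this estimate gives a = 41.0%, short of the top, so I put beta at 46.1%. The curve takes the electrophile as present from the start, as it is in eta but not in alpha, and for those two flasks I stopped without a figure.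

The forecast named beta as highest, with 41.5% for alpha, 45% for eta and 49% for beta, above my figure, holding that “target is near its peak in the all-at-once flask”.

The simulation gave beta as highest, with 41.9% for alpha, 44.9% for eta and 49.0% for beta. In beta, the impurity step had half of its turnover up to the asked time behind it by 0.298 h and over-reaction by 3.65 h, while free base still stood at 15.6% of its charge at 8.00 h. Beta ended with 32.4% electrophile, where the curve reads 49.0%; the neighbouring beta with 0.064 M impurity ended with 44.8% electrophile, where the curve reads 44.3%, and it held 44.2% target.

The constants used here were drawn at random within sensible limits.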